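**Retrosynthetic overview**

1. The ten-membered ring is closed last, at C5=C6, by intramolecular Horner–Wadsworth–Emmons olefination of a C6 aldehyde with a C5 phosphonoacetate; just before it the γ-lactone (C7–O–C19, C17–C8) is made by SmI2 Reformatsky cyclisation onto a C8 ketone.
2. C8–C9 comes from a Felkin–Anh-controlled Nozaki–Hiyama–Kishi addition of a C6–C8 alkenyl bromide (from (R)-benzyl glycidyl ether) to a C9 aldehyde; C3–C4 from Michael addition of the C2 methyl ketone enolate to trimethyl 2-phosphonoacrylate; C14 and C2 from two hydroxyl-directed reductions (1,3-anti, then 1,3-syn).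
3. The six-membered ring is made first: C1–C10 and C12–C13 form together in a Michael/aldol/lactonisation cascade of 3-methylpentane-2,4-dione (C13, C14, C1, C15, C2, C3) with ethyl (2E)-3-methyl-4-oxobut-2-enoate (C9–C12, C20).
4. Enabling feature: on the six-membered ring (C1, C10–C14) the C9 branch at C10 and the hydroxyl at C12 are cis-1,3, and the quaternary C1 lies between two oxygenated carbons (C2, C14). C9 at the acid level can therefore be tied to O12 as a temporary γ-lactone bridge (6-oxabicyclo[3.2.1]octane), and C2–C1–C14 becomes a symmetrical 1,3-diketone.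
5. Ring order: six-membered carbocycle (with the temporary lactone bridge) → γ-lactone → ten-membered ring.

Key step: step 1

Remark (numbering): briarane numbering is used: C1 is the methyl-bearing quaternary carbon, C2–C9 run through the ten-membered ring to C10, C11–C14 complete the six-membered ring, C15 is the methyl on C1, C16 the ester carbon on C5, C17–C19 the lactone carbons (C18 methyl), C20 the methyl on C11; β is the face of the six-membered ring that carries C15.
Remark (assumption): 1, 2, 9, 14 and 22 are taken as commercial; the quinine-derived squaramide is assumed to shield the face of C10 that leads to 5, otherwise its quinidine-derived pseudoenantiomer is used.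
Remark (mixtures): 10–13, 19–21 and 23–27 are epimer mixtures at the phosphonate-bearing C5, and 17, 23 and 24 also at the CHBr carbon; these centres are lost in steps 11, 17 and 20.

**Route**

Step 1
Reactants: 1 3-methylpentane-2,4-dione; 2 ethyl (2E)-3-methyl-4-oxobut-2-enoate
Product: 5 (1S,2S,5S,8R)-2-acetyl-2,8-dimethyl-6-oxabicyclo[3.2.1]octane-3,7-dione, via Michael adduct 3 (not isolated), via ketol ester 4 (not isolated)
Conditions: 3-{[3,5-bis(trifluoromethyl)phenyl]amino}-4-{[(8α,9S)-6'-methoxycinchonan-9-yl]amino}cyclobut-3-ene-1,2-dione (5 mol%), CH2Cl2, −20 °C → rt; then DBU (0.2 equiv), 4 Å molecular sieves, rt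
Reagents that add atoms: none
Why: The tertiary amine of the squaramide deprotonates 1 and its central carbon (C1) adds to C10 of 2 (β to the aldehyde, α to the ester) to give 3; with DBU one acetyl group enolises, C13 adds to the C12 aldehyde to give ketol 4, and the C12 alkoxide acylates the cis-1,3-disposed C9 ester with loss of ethanol. The closest known reaction type is the amine- or base-mediated Michael/aldol [3+3] annulation of 1,3-dicarbonyl compounds with enals, here followed by lactonisation of the γ-hydroxy ester. The carbocycle closes in a 6-(enolendo)-exo-trig aldol addition and the lactone bridge in a 5-exo-trig acyl transfer. C10 is set by the catalyst in the Michael step; C11 and C12 stay epimerisable (enolisation of the α-branched aldehyde, retro-aldol) until the lactone closes, which is possible only with O12 cis to C9 and places the C20 methyl on the open side next to the lactone bridge; C1 becomes stereogenic only in the aldol step, because the two acetyl groups of 1 are identical, and the bicyclic chair is expected to hold the remaining acetyl group axial on the face away from the bridge (smaller A-value, less dipole repulsion with the ring ketone). The step needs attack at C10 and not C11, which the stronger activation by the aldehyde and the methyl group on C11 secure, and ring closure through a methyl ketone, which the symmetry of 1 secures because either acetyl group gives the same constitution. Once closed, the lactone cannot undergo retro-aldol or β-elimination (both would need a bridgehead double bond), so it traps the all-cis C10/C11/C12 array and protects O12.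

Step 2
Reactants: 5 (1S,2S,5S,8R)-2-acetyl-2,8-dimethyl-6-oxabicyclo[3.2.1]octane-3,7-dione
Product: 6 (1S,2S,5S,6R)-2-acetyl-5-hydroxy-N,N,2,6-tetramethyl-3-oxocyclohexane-1-carboxamide (12β-OH, C9 dimethylamide)
Conditions: Me2NH·HCl (3 equiv), AlMe3 (3 equiv), CH2Cl2, 0 °C → rt; aq. Rochelle salt
Reagents that add atoms: dimethylamine hydrochloride, CNC.Cl
Why: Aluminium amide aminolysis of a lactone: the Lewis acidic MeAl(Cl)NMe2 should open the bridged γ-lactone at C9 while the two ketones, both next to the quaternary C1, are left alone; no stereocentre is touched, and the tertiary amide is too poor an acyl donor to relactonise or to be attacked by the enolate of step 5.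

Step 3
Reactants: 6 hydroxy keto amide
Product: 7 diol amide (as 6 with the C14 ketone reduced to the 14α alcohol; 12β,14α-diol)
Conditions: Me4NBH(OAc)3 (5 equiv), MeCN/AcOH 1:1, −30 °C
Reagents that add atoms: none
Why: Saksena–Evans hydroxyl-directed reduction: the alkoxyborohydride formed at O12 should deliver hydride intramolecularly to the C14 ketone from the face of O12, which gives the 1,3-anti (14α) alcohol, while the undirected C2 ketone and the amide do not react.

Step 4
Reactants: 7 diol amide
Product: 8 12-O-TBS ether of 7 (14α-OH free)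
Conditions: TBSCl (1.2 equiv), imidazole, DMF, 0 °C
Reagents that add atoms: tert-butyldimethylsilyl chloride, CC(C)(C)[Si](C)(C)Cl
Why: Silylation: the C12 hydroxyl sits between CH and CH2, whereas the C14 hydroxyl is neopentylic (next to quaternary C1), so TBSCl/imidazole should silylate O12 only.

Step 5
Reactants: 8 12-O-TBS ether; 9 trimethyl 2-phosphonoacrylate
Product: 10 phosphonate ketone (8 with the acetyl group extended to C2(=O)–C3H2–C4H2–C5H(CO2Me)P(O)(OMe)2)
Conditions: LiN(SiMe3)2 (2.2 equiv), THF, −78 °C; then 9 (1.1 equiv), −78 → −40 °C; aq. NH4Cl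
Reagents that add atoms: none
Why: Michael addition of a ketone enolate to a 2-phosphonoacrylate: the base forms the C14 alkoxide and the only possible enolate of the C2 ketone (at C3, since C1 is quaternary), which should add to the unsubstituted β-carbon of 9 to give a stabilised phosphonoacetate anion; the new C5 centre is a mixture and is lost in step 20.

Step 6
Reactants: 10 phosphonate ketone
Product: 11 syn-diol (10 with the C2 ketone reduced to the carbinol syn to the 14α-OH, C2 as in the target)
Conditions: Et2BOMe (1.2 equiv), THF/MeOH 4:1, −78 °C; NaBH4, −78 °C; AcOH quench, evaporation from MeOH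
Reagents that add atoms: none
Why: Narasaka–Prasad reduction: Et2BOMe ties O14 and the C2 carbonyl into a six-membered boron chelate and external hydride attacks axially, which should give the 1,3-syn diol and thus the C2 configuration of the target; ester, phosphonate and amide survive NaBH4 at −78 °C.

Step 7
Reactants: 11 syn-diol
Product: 12 2,14-diacetate of 11
Conditions: Ac2O, Et3N, DMAP, CH2Cl2, rt
Reagents that add atoms: acetic anhydride, CC(=O)OC(C)=O
Why: DMAP-catalysed acylation of both hindered secondary alcohols installs the final C2 and C14 acetates while O12 stays silylated.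

Step 8
Reactants: 12 diacetate amide
Product: 13 C9 aldehyde (12 with CONMe2 replaced by CHO)
Conditions: Cp2Zr(H)Cl (1.6 equiv), THF, rt
Reagents that add atoms: none
Why: Chemoselective reduction of a tertiary amide to the aldehyde with Schwartz's reagent Cp2Zr(H)Cl, whose zirconium hemiaminal does not over-reduce and which should leave the acetates, the methyl ester and the phosphonate untouched; the neutral conditions do not epimerise C10.

Step 9
Reactants: 14 (2R)-2-[(benzyloxy)methyl]oxirane
Product: 15 (2R)-1-(benzyloxy)but-3-en-2-ol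
Conditions: Me3S+ I− (3 equiv), n-BuLi (2.9 equiv), THF, −10 °C → rt
Reagents that add atoms: trimethylsulfonium iodide, C[S+](C)C.[I-]
Why: One-carbon homologation of an epoxide to an allylic alcohol with dimethylsulfonium methylide: the ylide opens the terminal epoxide carbon and the sulfonium betaine eliminates Me2S, so the carbinol stereocentre (future C7) is retained.

Step 10
Reactants: 15 (2R)-1-(benzyloxy)but-3-en-2-ol
Product: 16 {[(2R)-1-(benzyloxy)but-3-en-2-yl]oxy}triethylsilane
Conditions: TESCl, imidazole, CH2Cl2, 0 °C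
Reagents that add atoms: chlorotriethylsilane, CC[Si](Cl)(CC)CC
Why: Standard silylation of a secondary alcohol; the TES group is chosen because it can later be removed in the presence of the C12 TBS ether.

Step 11
Reactants: 16 TES ether
Product: 18 {[(2S)-1-(benzyloxy)-3-bromobut-3-en-2-yl]oxy}triethylsilane, via vicinal dibromide 17 (not isolated)
Conditions: Br2, CH2Cl2, −78 °C; then DBU, DMF, 70 °C
Reagents that add atoms: bromine, BrBr
Why: Bromine addition and dehydrobromination: DBU removes the more acidic proton on the internal, bromine-bearing carbon next to the oxygenated carbon and expels the primary bromide, which should give the 2-bromo-1-alkene; C7 is not involved (the descriptor changes only through priorities).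

Step 12
Reactants: 13 C9 aldehyde; 18 alkenyl bromide
Product: 19 allylic alcohol (C9 carbinol in the target configuration, carrying the C8(=CH2)–C7H(OTES)–C6H2OBn branch)
Conditions: CrCl2 (6 equiv), NiCl2 (2 mol%), DMSO, rt
Reagents that add atoms: none
Why: Nozaki–Hiyama–Kishi coupling: the alkenylchromium species from 18 adds to the aldehyde in the presence of esters and phosphonate, and Felkin–Anh control by C10 (quaternary C1 as the large group anti to the nucleophile, H10 beside the incoming carbon) should set the C9 configuration of the target.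

Step 13
Reactants: 19 allylic alcohol
Product: 20 9-acetate of 19
Conditions: Ac2O, pyridine, DMAP, CH2Cl2, rt
Reagents that add atoms: acetic anhydride, CC(=O)OC(C)=O
Why: DMAP-catalysed acylation installs the final C9 acetate; no other free hydroxyl is present.

Step 14
Reactants: 20 9-acetate
Product: 21 C7 alcohol (20 without the TES group)
Conditions: PPTS (0.2 equiv), MeOH/CH2Cl2 1:1, 0 °C
Reagents that add atoms: none
Why: Acid-catalysed methanolysis of a silyl ether: a secondary TES ether is cleaved far faster than the secondary TBS ether at C12, and acetates and the benzyl ether are stable.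

Step 15
Reactants: 21 C7 alcohol; 22 2-bromopropanoyl bromide
Product: 23 C7 2-bromopropanoate of 21
Conditions: 22 (1.5 equiv), pyridine, CH2Cl2, −20 °C
Reagents that add atoms: none
Why: Acylation of the C7 allylic alcohol with an acid bromide brings in C17–C19 as an α-bromo ester; the CHBr centre is a mixture and becomes the enolate carbon in step 17.

Step 16
Reactants: 23 bromopropanoate
Product: 24 C8 ketone (23 with C8=CH2 cleaved to C8=O)
Conditions: OsO4 (2 mol%), NaIO4 (4 equiv), 2,6-lutidine, dioxane/H2O 3:1, rt
Reagents that add atoms: sodium periodate, [Na+].[O-]I(=O)(=O)=O (oxygen passed on through catalytic OsO4, O=[Os](=O)(=O)=O)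
Why: Lemieux–Johnson cleavage of the only alkene in the molecule turns the 1,1-disubstituted C8 methylene into the C8 ketone; the buffered conditions should spare the α-acyloxy stereocentres C7 and C9.

Step 17
Reactants: 24 C8 ketone
Product: 25 γ-lactone (C7–O–C19(=O)–C17H(CH3)–C8(OH) ring closed; C6 benzyl ether)
Conditions: SmI2 (2.2 equiv), THF, −78 °C; aq. NH4Cl
Reagents that add atoms: none
Why: Intramolecular SmI2 Reformatsky reaction: the samarium enolate from the α-bromo ester adds to the C8 ketone and closes the five-membered lactone; the bulky C9 branch should take the position trans to the C7 benzyloxymethyl group (tertiary hydroxyl cis to it), and the C17 methyl should end trans to the C9 branch, the more stable arrangement that epimerisation α to the lactone carbonyl would also reach.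

Step 18
Reactants: 25 γ-lactone benzyl ether
Product: 26 C6 primary alcohol of 25
Conditions: H2 (1 atm), Pd/C (10%), EtOAc, rt
Reagents that add atoms: none
Why: Hydrogenolysis of the benzyl ether; the molecule has no alkene or halide at this stage, and silyl ether, acetates, lactone and phosphonate are inert.

Step 19
Reactants: 26 primary alcohol
Product: 27 C6 aldehyde
Conditions: Dess–Martin periodinane, NaHCO3, CH2Cl2, 0 °C → rt
Reagents that add atoms: none
Why: Dess–Martin oxidation of the only primary alcohol under buffered, non-basic conditions, which should keep the α-acyloxy aldehyde configurationally intact; the tertiary C8 hydroxyl cannot be oxidised.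

Step 20
Reactants: 27 C6 aldehyde
Product: 28 12-O-TBS ether of the target (ten-membered ring closed at C5=C6)
Conditions: LiCl (10 equiv), iPr2NEt (5 equiv), MeCN, 0.001 M (syringe-pump addition), rt
Reagents that add atoms: none
Why: Intramolecular Horner–Wadsworth–Emmons olefination under Masamune–Roush conditions at high dilution: the lithium-chelated phosphonoacetate anion adds to the C6 aldehyde and closes the ten-membered ring, and the α-substituted phosphonoacetate should give the alkene with C7 cis to C4 and trans to the ester, which is both the usual outcome and the less strained geometry in the ring.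

Step 21
Reactants: 28 12-O-TBS ether
Product: 29 target CNP0233742.2
Conditions: HF·pyridine, pyridine, THF, 0 °C → rt
Reagents that add atoms: none
Why: Fluoride cleavage of the secondary TBS ether with buffered HF·pyridine, which should leave the three acetates, the lactone, the tertiary alcohol and the unsaturated ester untouched.

**Compound list**

1 | 3-methylpentane-2,4-dione | CC(=O)C(C)C(C)=O | starting material
2 | ethyl (2E)-3-methyl-4-oxobut-2-enoate | CCOC(=O)/C=C(\C)C=O | starting material
3 | Michael adduct: ethyl (2S)-3,3-diacetyl-2-(1-oxopropan-2-yl)butanoate (epimers at the formyl-bearing carbon) | CCOC(=O)[C@H](C(C)(C(C)=O)C(C)=O)C(C)C=O | intermediate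
4 | ketol ester: ethyl (1S,2S,5S,6R)-2-acetyl-5-hydroxy-2,6-dimethyl-3-oxocyclohexane-1-carboxylate | CCOC(=O)[C@H]1[C@@H](C)[C@@H](O)CC(=O)[C@]1(C)C(C)=O | intermediate
5 | (1S,2S,5S,8R)-2-acetyl-2,8-dimethyl-6-oxabicyclo[3.2.1]octane-3,7-dione | O=C1[C@H]2[C@@H](C)[C@@H](O1)CC(=O)[C@]2(C)C(C)=O | intermediate
6 | (1S,2S,5S,6R)-2-acetyl-5-hydroxy-N,N,2,6-tetramethyl-3-oxocyclohexane-1-carboxamide | CN(C)C(=O)[C@H]1[C@@H](C)[C@@H](O)CC(=O)[C@]1(C)C(C)=O | intermediate
7 | diol amide: 6 with the ring ketone reduced to the 14α alcohol (12β,14α-diol) | CN(C)C(=O)[C@H]1[C@@H](C)[C@@H](O)C[C@H](O)[C@]1(C)C(C)=O | intermediate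
8 | 12-O-TBS ether of 7 | CN(C)C(=O)[C@H]1[C@@H](C)[C@@H](O[Si](C)(C)C(C)(C)C)C[C@H](O)[C@]1(C)C(C)=O | intermediate
9 | trimethyl 2-phosphonoacrylate (methyl 2-(dimethoxyphosphoryl)prop-2-enoate) | COC(=O)C(=C)P(=O)(OC)OC | starting material
10 | phosphonate ketone: 8 with C2(=O)–C3H2–C4H2–C5H(CO2Me)P(O)(OMe)2 in place of the acetyl group | CN(C)C(=O)[C@H]1[C@@H](C)[C@@H](O[Si](C)(C)C(C)(C)C)C[C@H](O)[C@]1(C)C(=O)CCC(C(=O)OC)P(=O)(OC)OC | intermediate
11 | syn-diol: 10 with C2 reduced to the carbinol syn to the 14α-OH | CN(C)C(=O)[C@H]1[C@@H](C)[C@@H](O[Si](C)(C)C(C)(C)C)C[C@H](O)[C@]1(C)[C@H](O)CCC(C(=O)OC)P(=O)(OC)OC | intermediate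
12 | 2,14-diacetate of 11 | CN(C)C(=O)[C@H]1[C@@H](C)[C@@H](O[Si](C)(C)C(C)(C)C)C[C@H](OC(C)=O)[C@]1(C)[C@H](OC(C)=O)CCC(C(=O)OC)P(=O)(OC)OC | intermediate
13 | C9 aldehyde: 12 with CHO in place of CONMe2 | O=C[C@H]1[C@@H](C)[C@@H](O[Si](C)(C)C(C)(C)C)C[C@H](OC(C)=O)[C@]1(C)[C@H](OC(C)=O)CCC(C(=O)OC)P(=O)(OC)OC | intermediate
14 | (2R)-2-[(benzyloxy)methyl]oxirane ((R)-benzyl glycidyl ether) | C(OC[C@H]1CO1)c1ccccc1 | starting material
15 | (2R)-1-(benzyloxy)but-3-en-2-ol | C(OC[C@@H](C=C)O)c1ccccc1 | intermediate
16 | {[(2R)-1-(benzyloxy)but-3-en-2-yl]oxy}triethylsilane | C(OC[C@@H](C=C)O[Si](CC)(CC)CC)c1ccccc1 | intermediate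
17 | vicinal dibromide: {[(2S)-1-(benzyloxy)-3,4-dibromobutan-2-yl]oxy}triethylsilane (epimers at CHBr) | C(OC[C@@H](C(Br)CBr)O[Si](CC)(CC)CC)c1ccccc1 | intermediate
18 | {[(2S)-1-(benzyloxy)-3-bromobut-3-en-2-yl]oxy}triethylsilane | C(OC[C@@H](C(Br)=C)O[Si](CC)(CC)CC)c1ccccc1 | intermediate
19 | allylic alcohol: C9 carbinol bearing C8(=CH2)–C7H(OTES)–C6H2OBn, core as 13 | c1ccccc1COC[C@H](O[Si](CC)(CC)CC)C(=C)[C@H](O)[C@H]1[C@@H](C)[C@@H](O[Si](C)(C)C(C)(C)C)C[C@H](OC(C)=O)[C@]1(C)[C@H](OC(C)=O)CCC(C(=O)OC)P(=O)(OC)OC | intermediate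
20 | 9-acetate of 19 | c1ccccc1COC[C@H](O[Si](CC)(CC)CC)C(=C)[C@H](OC(C)=O)[C@H]1[C@@H](C)[C@@H](O[Si](C)(C)C(C)(C)C)C[C@H](OC(C)=O)[C@]1(C)[C@H](OC(C)=O)CCC(C(=O)OC)P(=O)(OC)OC | intermediate
21 | C7 alcohol: 20 without the TES group | c1ccccc1COC[C@H](O)C(=C)[C@H](OC(C)=O)[C@H]1[C@@H](C)[C@@H](O[Si](C)(C)C(C)(C)C)C[C@H](OC(C)=O)[C@]1(C)[C@H](OC(C)=O)CCC(C(=O)OC)P(=O)(OC)OC | intermediate
22 | 2-bromopropanoyl bromide (racemic) | CC(Br)C(Br)=O | starting material
23 | C7 2-bromopropanoate of 21 | c1ccccc1COC[C@H](OC(=O)C(C)Br)C(=C)[C@H](OC(C)=O)[C@H]1[C@@H](C)[C@@H](O[Si](C)(C)C(C)(C)C)C[C@H](OC(C)=O)[C@]1(C)[C@H](OC(C)=O)CCC(C(=O)OC)P(=O)(OC)OC | intermediate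
24 | C8 ketone: 23 with C8=O in place of C8=CH2 | c1ccccc1COC[C@H](OC(=O)C(C)Br)C(=O)[C@H](OC(C)=O)[C@H]1[C@@H](C)[C@@H](O[Si](C)(C)C(C)(C)C)C[C@H](OC(C)=O)[C@]1(C)[C@H](OC(C)=O)CCC(C(=O)OC)P(=O)(OC)OC | intermediate
25 | γ-lactone with 8-OH and 17-methyl as in the target, C6 benzyl ether, open C3–C5 phosphonate chain | c1ccccc1COC[C@@H]2OC(=O)[C@H](C)[C@@]2(O)[C@H](OC(C)=O)[C@H]1[C@@H](C)[C@@H](O[Si](C)(C)C(C)(C)C)C[C@H](OC(C)=O)[C@]1(C)[C@H](OC(C)=O)CCC(C(=O)OC)P(=O)(OC)OC | intermediate
26 | C6 primary alcohol of 25 | OC[C@@H]2OC(=O)[C@H](C)[C@@]2(O)[C@H](OC(C)=O)[C@H]1[C@@H](C)[C@@H](O[Si](C)(C)C(C)(C)C)C[C@H](OC(C)=O)[C@]1(C)[C@H](OC(C)=O)CCC(C(=O)OC)P(=O)(OC)OC | intermediate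
27 | C6 aldehyde of 26 | O=C[C@@H]2OC(=O)[C@H](C)[C@@]2(O)[C@H](OC(C)=O)[C@H]1[C@@H](C)[C@@H](O[Si](C)(C)C(C)(C)C)C[C@H](OC(C)=O)[C@]1(C)[C@H](OC(C)=O)CCC(C(=O)OC)P(=O)(OC)OC | intermediate
28 | 12-O-TBS ether of the target | COC(=O)/C1=C/[C@@H]2OC(=O)[C@H](C)[C@@]2(O)[C@H](OC(C)=O)[C@H]2[C@@H](C)[C@@H](O[Si](C)(C)C(C)(C)C)C[C@H](OC(C)=O)[C@]2(C)[C@H](OC(C)=O)CC1 | intermediate
29 | target CNP0233742.2 (2,9,14-triacetoxy-8,12-dihydroxy briarane lactone, C16 methyl ester) | COC(=O)/C1=C/[C@@H]2OC(=O)[C@H](C)[C@@]2(O)[C@H](OC(C)=O)[C@H]2[C@@H](C)[C@@H](O)C[C@H](OC(C)=O)[C@]2(C)[C@H](OC(C)=O)CC1 | target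

**Step count**

Total step count: 21. Longest linear sequence: 18 steps (steps 1–8 and 12–21, from 1 and 2 to 29); steps 9–11 make the alkenyl bromide 18.

**Steps most likely to fail**

Step 20. The closure may lose out to oligomerisation because of the transannular strain of the ten-membered ring, and the α-acyloxy aldehyde may epimerise at C7 under the base. The fallback closes the same bond by ring-closing metathesis. It sets out from alcohol 26, whose phosphonoacetate is methylenated with aqueous formaldehyde and K2CO3 to the 2-substituted acrylate F1. Dess–Martin oxidation gives the acrylate aldehyde F2, and methylenation with Ph3P=CH2 at −78 °C gives the diene F3. Ring-closing metathesis with the second-generation Hoveyda–Grubbs catalyst in toluene at 80 °C under high dilution should then give 28, where the fallback rejoins the route.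

Step 1. The enantiomeric purity may erode, because the Michael addition is reversible until the lactone trap closes, or the catalyst may discriminate the two faces of C10 poorly. The fallback is a classical resolution. It sets out again from 1 and 2: the cascade is run with DBU alone, which gives 5 together with the mirror-image lactone F4. The mixture is opened with the aluminium amide made from (R)-1-phenylethanamine and AlMe3 to the hydroxy amide F5 and the diastereomeric hydroxy amide F6, which are separated by crystallisation or chromatography. F5 is relactonised with TsOH in toluene at 80 °C, which returns enantiopure 5 and frees the amine.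

Step 17. SmI2 may reduce the α-acyloxy ketone (loss of the C9 acetate or of the C7 ester) faster than the Reformatsky addition takes place, or the addition may take the wrong face of C8. The fallback replaces the Reformatsky reaction by a copper hydride reductive aldol cyclisation. It sets out from alcohol 21, which is cleaved with OsO4/NaIO4 to the hydroxy ketone F7 and acylated with acryloyl chloride and iPr2NEt to the acrylate F8. [(Ph3P)CuH]6 in toluene then reduces the acrylate to a copper enolate that adds to the C8 ketone and should give lactone 25 directly, where the route is rejoined.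

Further compounds
F1 | step 20 | 2-substituted acrylate: 26 with C5(=CH2)CO2Me in place of the phosphonoacetate | OC[C@@H]2OC(=O)[C@H](C)[C@@]2(O)[C@H](OC(C)=O)[C@H]1[C@@H](C)[C@@H](O[Si](C)(C)C(C)(C)C)C[C@H](OC(C)=O)[C@]1(C)[C@H](OC(C)=O)CCC(=C)C(=O)OC
F2 | step 20 | acrylate aldehyde: C6 aldehyde of F1 | O=C[C@@H]2OC(=O)[C@H](C)[C@@]2(O)[C@H](OC(C)=O)[C@H]1[C@@H](C)[C@@H](O[Si](C)(C)C(C)(C)C)C[C@H](OC(C)=O)[C@]1(C)[C@H](OC(C)=O)CCC(=C)C(=O)OC
F3 | step 20 | diene: F2 with the aldehyde methylenated to the C6 vinyl group | C=C[C@@H]2OC(=O)[C@H](C)[C@@]2(O)[C@H](OC(C)=O)[C@H]1[C@@H](C)[C@@H](O[Si](C)(C)C(C)(C)C)C[C@H](OC(C)=O)[C@]1(C)[C@H](OC(C)=O)CCC(=C)C(=O)OC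
F4 | step 1 | (1R,2R,5R,8S)-2-acetyl-2,8-dimethyl-6-oxabicyclo[3.2.1]octane-3,7-dione | O=C1[C@@H]2[C@H](C)[C@H](O1)CC(=O)[C@@]2(C)C(C)=O
F5 | step 1 | hydroxy amide from 5 and (R)-1-phenylethanamine | C[C@@H](NC(=O)[C@H]1[C@@H](C)[C@@H](O)CC(=O)[C@]1(C)C(C)=O)c1ccccc1
F6 | step 1 | hydroxy amide from F4 and (R)-1-phenylethanamine | C[C@@H](NC(=O)[C@@H]1[C@H](C)[C@H](O)CC(=O)[C@@]1(C)C(C)=O)c1ccccc1
F7 | step 17 | hydroxy ketone: 21 with C8=O in place of C8=CH2 | c1ccccc1COC[C@H](O)C(=O)[C@H](OC(C)=O)[C@H]1[C@@H](C)[C@@H](O[Si](C)(C)C(C)(C)C)C[C@H](OC(C)=O)[C@]1(C)[C@H](OC(C)=O)CCC(C(=O)OC)P(=O)(OC)OC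
F8 | step 17 | C7 acrylate of F7 | c1ccccc1COC[C@H](OC(=O)C=C)C(=O)[C@H](OC(C)=O)[C@H]1[C@@H](C)[C@@H](O[Si](C)(C)C(C)(C)C)C[C@H](OC(C)=O)[C@]1(C)[C@H](OC(C)=O)CCC(C(=O)OC)P(=O)(OC)OC
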